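Late in a run the target is exposed to dissolved gas and can pass on to over-reacted product, so what stands at 10 min, 20 min and 40 min depends on how much starting material reached the target first, and how much target has since been lost.

common to all: gas phase 0.95 mM (held)
- maple: starting material 13 mM; run made earlier
- alder: starting material 30 mM; run made earlier
- Saturday's: starting material 20 mM; time 10 min
- Friday's: starting material 20 mM; time 20 min
- Thursday's: starting material 20 mM; time 40 min
- maple (time / min: over-reacted product / %, target / %, starting material / %): 0.500: 0.5, 2.2, 95.1; 0.833: 0, 3.7, 92.6; 1.50: 0.8, 7.2, 87.3; 3.00: 0.8, 14.0, 76.8; 6.00: 0.1, 24.7, 60.2
- alder (time / min: over-reacted product / %, target / %, starting material / %): 1.33: 0.3, 5.1, 82.1; 2.50: 0.6, 9.6, 71.4; 4.00: 0, 15.8, 58.6; 5.00: 0, 17.6, 53.3; 6.00: 0.7, 20.4, 48.5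

(each reading ± 0.5 percentage points)
- percentages count the starting material that a species holds: one self-condensation product counts as two
- at the start none of the gas is dissolved
- candidate steps: gas phase <-> dissolved gas; starting material + dissolved gas -> target; dissolved gas + target -> over-reacted product; 2 starting material -> self-condensation product; starting material -> decomposition product
1. which of these there is most of at the end, counted by the starting material in it, Saturday's (target / over-reacted product / starting material)
2. which of these there is most of at the end, counted by the starting material in it, Friday's (target / over-reacted product / starting material)
3. which of these there is most of at the end, counted by the starting material in it, Thursday's (target / over-reacted product / starting material)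
4. amount of the one of these that there is most of at the end, in percent of the starting material charged, Saturday's
5. amount of the one of these that there is most of at the end, in percent of the starting material charged, Friday's
6. amount of the one of these that there is most of at the end, in percent of the starting material charged, Thursday's

The ladder is read from the last readings, taking mean starting material as the midpoint of the charge and the end value. Uptake of gas is the first rung. Target per unit of starting material comes at 0.0514 min⁻¹ in maple and 0.0458 min⁻¹ in alder, despite charges of 13 mM and 30 mM. These stand in a ratio of 1.12 while the charges stand at 2.31, so dissolved gas is taken to stay near 0.95 mM, and the gas route is treated as pseudo-first-order, with a mean constant of 0.0486 min⁻¹.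

The missing balance, divided by time and mean starting material squared, gives 0.0390 min⁻¹ and 0.0919 min⁻¹. These stand in a ratio of 2.36, with the charges at 2.31, which marks self-condensation. At 20 mM its constant is 0.0606 min⁻¹.

The over-reaction constant, a loose reading, is 0.00591 min⁻¹. The time scales at 20 mM are then 16.5 min for self-condensation, 20.6 min for the gas route and 169 min for over-reaction.

The split, self-condensation over gas route at the charge, is 1.25. At any moment, the rate of the gas route over that of self-condensation is 1/(split × fraction of starting material left).

Integrating both routes for Friday's, then putting the first target back in for a second round, with mean target at 2/3 of its end value:

u = 1 − exp(−gas-route constant × time) = 0.622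
starting material = (1 − u)/(1 + split × u) = 21.3%
first target = ln(1 + split × u)/split = 46.0%
over-reacted product = 3.63%
target after that loss = 42.4%

The same reckoning puts starting material ahead of target in Saturday's, at 41.6% against 30.2%, and target ahead of starting material in Thursday's, at 49.1% against 6.92%.

The forecast, with “gas stays near saturation”, names the same species at 40%, 46% and 54%, its two target figures standing above this reckoning.

Saturday's flask gives starting material at 39.1%. Friday's flask gives target at 43.2%. Thursday's flask gives target at 49.9%.

    gas phase ⇌ dissolved gas, rate k1*(csat - [dissolved gas]) (kL = 25.0 min⁻¹)
    starting material + dissolved gas → target (k = 55.0 M⁻¹ min⁻¹)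
    dissolved gas + target → over-reacted product (k = 5.30 M⁻¹ min⁻¹)
    2 starting material → self-condensation product (k = 1.70 M⁻¹ min⁻¹)
    starting material → decomposition product (k = 5.00 × 10⁻⁴ min⁻¹)

In Friday's at 20.0 min, the gas route uses starting material 4.0 times as fast as self-condensation, and the split with the 19.3% left gives 4.15. In the neighbour of Friday's left until 50 min, 3.3% of starting material remains, the same quotient is 24.2, and target stands at 49.7% beside 10.0% of over-reacted product.

The runs are calculated with constants of no real substance, noise included.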